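The amounts of target in the earliest readings hold most of what we need, so we start from them.

| flask | starting material | coupling partner | time |
|---|---|---|---|
| Tuesday's | 0.100 M | 0.110 M |  |
| Monday's | 0.0600 M | 0.0700 M |  |
| Thursday's | 0.100 M | 0.170 M |  |
| Wednesday's | 0.200 M | 0.0550 M | 72 min |

- Tuesday's run (time / min: [target] / M): 12: 0.0143; 24: 0.0242; 36: 0.0309; 48: 0.0341; 60: 0.0364; 72: 0.0381
- Monday's run (time / min: [target] / M): 12: 0.0076; 24: 0.0124; 36: 0.0164; 48: 0.0192; 60: 0.0215; 72: 0.0234
- Thursday's run (time / min: [target] / M): 12: 0.0210; 24: 0.0333; 36: 0.0398; 48: 0.0431; 60: 0.0438; 72: 0.0440

(readings scatter by 3 × 10⁻⁴ M)

- Overall: starting material + coupling partner -> target.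
- Constant volume, constant temperature.
- Bound and free are read together.
- An order is taken over about fifteen percent of the charge, up and down.

- the exponent of [starting material] in the starting rate at the charge of the Tuesday's run (at the point where two percent of the starting material have become target) (one fixed amount of target, the same in the runs compared)
- the exponent of [coupling partner] in the starting rate at the charge of the Tuesday's run (at the point where two percent of the starting material have become target)
- target in the Wednesday's run at 72 min, as a share of the starting material charged

We carry one quantity, g, the rate per partner: the starting slope of target divided by the coupling partner charged. If g stays put when the partner changes, the rate is first order in partner, and how g moves with the charge of starting material gives that exponent, n.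

There are two ways to the slope, each a parabola through the origin. The first uses the readings at 12 min and 24 min. It gives g = 0.0125 min⁻¹ for Tuesday's run, 0.0124 min⁻¹ for Thursday's and 0.0107 min⁻¹ for Monday's, so n = 0.302. The second uses the readings at 24 min and 36 min. It gives 0.0119 min⁻¹, 0.0115 min⁻¹ and 0.00913 min⁻¹ in the same order, so n = 0.518, higher than by the first way.

Thursday's g over Tuesday's comes to 0.994 by the first way and 0.965 by the second, so we take first order in partner. They part on n, and the parting lies in Monday's run. There the increments of target fall by 0.00280 M from the first to the second, then by 8.00 × 10⁻⁴ M from the second to the third, while a drop reckoned from three readings has a scatter of 7.35 × 10⁻⁴ M. Monday's first reading looks high, it enters the first way with weight 4, and the second way does not use it. We therefore keep the second way: between Monday's and Tuesday's charges the exponent of starting material reads about half.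

For Wednesday's run, starting material stands above coupling partner, which makes the partner the limiting reagent. We treat the run as pseudo-first-order in it, with g = 0.0170 min⁻¹. That gives 0.0389 M of target, or 19.4% of the starting material, and it holds g at its starting value throughout.

The forecast gives 0.4 for the exponent of starting material, “suggesting saturation”, 1 for that of coupling partner, and 13.5% for Wednesday's share. It differs from ours on n and on Wednesday's share.

The flask gives exponents of 0.58 in starting material and 1.0 in coupling partner, and 15.8% for Wednesday's run, from these steps:

    starting material + coupling partner ⇌ target + by-product (0.5928 M⁻¹ min⁻¹, 0.1230 M⁻¹ min⁻¹)
    target + coupling partner → side product (0.08160 M⁻¹ min⁻¹)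
    2 starting material ⇌ idle substrate dimer, settled at all times (81.10 M⁻¹)

Early in Monday's and Tuesday's runs the forward step ran on starting material in balance with idle substrate dimer, at 0.00909 min⁻¹ and 0.0125 min⁻¹ per coupling partner charged, both at the same amount of target. Later in Wednesday's run, with target in the flask, the reverse step and the loss of target to side product ran beside the forward step, and at 72 min target stood at 0.0317 M, below the 0.0389 M that a steady g of 0.0170 min⁻¹ gives.

All runs were generated by integration on assumed constants, and the scatter is random.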